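**Reading turnover.** The constants of these flasks are hidden from us, so we work from readings.

| flask | substrate | free catalyst | temperature | remark | time |
|---|---|---|---|---|---|
| larch | 0.21 M | 0.09 mol% | 30 °C | run made earlier |  |
| cedar | 0.21 M | 0.36 mol% | 52 °C | run made earlier |  |
| ash | 0.32 M | 0.18 mol% | 30 °C | run made earlier |  |
| Friday's | 0.21 M | 0.18 mol% |  | at 20 °C until 6.0 min, from then on at 60 °C | 20 min |
| Thursday's | 0.21 M | 0.18 mol% |  | at 20 °C throughout | 6.0 min |

| run | time / min | product / % |
|---|---|---|
| larch | 0.833 | 0.5 |
| larch | 2.50 | 0.9 |
| larch | 4.00 | 1.7 |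
| larch | 6.00 | 2.5 |
| larch | 10.0 | 4.9 |
| larch | 12.0 | 5.7 |
| larch | 15.0 | 7.6 |
| cedar | 0.250 | 5.1 |
| cedar | 0.833 | 17.7 |
| cedar | 1.33 | 29.4 |
| cedar | 2.00 | 47.5 |
| cedar | 3.00 | 76.3 |
| cedar | 4.00 | 96.1 |
| cedar | 5.00 | 99.3 |
| ash | 1.33 | 1.8 |
| ash | 4.00 | 3.7 |
| ash | 8.00 | 5.1 |
| ash | 10.0 | 6.7 |
| ash | 15.0 | 10.6 |

(scatter of a reading: 0.5 percentage points)

- percentages count the substrate that a species holds: one idle complex counts as two
- reactions considered so far: catalyst intermediate B -> free catalyst + product; catalyst intermediate A -> catalyst intermediate B; substrate + catalyst intermediate B <-> idle complex; substrate + free catalyst <-> catalyst intermediate A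

- the flask that ends with the higher amount of product, in percent of the substrate charged, or "neither" when 2 percentage points or less lies between them (Friday's / Thursday's / neither)
- final product, as a percentage of the substrate charged, in Friday's
- final product, as a percentage of the substrate charged, in Thursday's

Turnover is product per minute divided by the catalyst charged, both as fractions of the substrate charged. The last larch reading gives 5.63 min⁻¹, and this larch turnover is the number we carry.

**Catalyst loading.** By hand, product per minute should follow the catalyst charged. No pair of runs isolates this, so we assume it, and we scale by 0.18 mol% in both flasks.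

**Substrate charge.** By hand, more substrate should go faster, but the last ash reading gives 3.93 min⁻¹, which is lower than larch. We read this as substrate holding catalyst back. Both flasks have larch's 0.21 M, so no correction is needed.

**Temperature step.** Cedar, read early at 0.833 min, gives 59.0 min⁻¹, a factor of 10.5 over larch between 30 °C and 52 °C. We let that factor grow evenly per degree. At 20 °C this gives 1.93 min⁻¹, and at 60 °C, beyond the runs, 139 min⁻¹.

**Time allowed.** Substrate, the limiting reagent, caps product at the charge, and cedar's 99.3% shows catalyst still working close to that cap. Thursday's should reach 2.08% in 6.0 min. By our estimate, with that turnover held steady, Friday's, once hot, needs about 4.00 min for the whole charge and has 14.0 min, so we expect it at the cap.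

**The result.** The forecast says Friday's, with 99.5% (93% to 100%) in Friday's and 1.9% (1% to 3.2%) in Thursday's, noting that “Nothing in the runs suggests catalyst death”. The flasks give 100% in Friday's and 1.78% in Thursday's, so Friday's ends higher.

    catalyst intermediate B → free catalyst + product (k = 0.510 s⁻¹, Ea = 61.0 kJ mol⁻¹)
    catalyst intermediate A → catalyst intermediate B (k = 1.10 s⁻¹, Ea = 75.0 kJ mol⁻¹)
    substrate + catalyst intermediate B ⇌ idle complex, settled at all times (K = 80.0 M⁻¹, ΔH = −32.0 kJ mol⁻¹)
    substrate + free catalyst ⇌ catalyst intermediate A (K = 56.0 M⁻¹, k = 6.20 M⁻¹ s⁻¹, Ea = 57.0 kJ mol⁻¹, ΔH = −30.0 kJ mol⁻¹)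
    (constants at 20 °C)

**The heat.** Friday's ends high because it leaves its starting temperature. The same flask held at 20 °C ends at 6.06%, and our turnover gives 6.96% for it. A Friday's held cool would still lead Thursday's by 4.3 percentage points, a part of the gap that comes from the longer time.

**A neighbour.** For a flask like Thursday's kept at 45 °C, the carried turnover becomes 27.9 min⁻¹, which gives 30.1% in 6.0 min. That flask gives 34.4%.

(The earlier runs and the new flask are simulated with made-up constants; noise was put on by code.)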